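A direct plan would acetylate 1,2,3,4-tetramethoxybenzene A1 to the acetophenone A2, join A2 to methyl isovanillate A3 by a Claisen condensation to give the 1,3-diketone A4, and close ring C by a dehydrogenative coupling of the enol oxygen of A4 with the last free C–H of ring A (bond O1–C8a).
Its weakest steps would be:
- The final O1–C8a ring closure of A4: it would have to oxidise one of two electron-rich rings selectively beside an oxidisable enol and a phenol, it has no close precedent, and it would place all the risk in the last step, after the whole skeleton has been invested.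
- The transient acylation and release of the 3'-phenol inside that step: masking that builds nothing and serves only to steer the oxidation.
- The Claisen condensation of A2 with the ester A3, which carries a free phenol: the phenoxide consumes base, the dianion is poorly soluble, and the hindered, ortho-methoxylated ketone enolate can condense with itself.

**Retrosynthetic overview**
Ring A carries five oxygens (O1 at C8a, OMe at C5–C8) and a single carbon substituent, the C4 carbonyl at C4a; C4 is a bare C=O between C4a and C3, the equivalent of carbon monoxide.
Ring C is therefore cut at three bonds at once, C4a–C4, C4–C3 and O1–C2, which leads to 2-iodo-3,4,5,6-tetramethoxyphenol (5), CO and 5-ethynyl-2-methoxyphenol (8).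
Rings A and B are bought as benzene rings; ring C is the only ring made, and it closes last at O1–C2, in the same operation that builds C4 from CO.
O1 is present as the phenol OH from the start (no late C–H oxidation), no diketone or enolate condensation is needed, and the 3'-OH stays free throughout.
The iodine enters the single free C–H of 2,3,4,5-tetramethoxyphenol, the future C4a, so no regiochemical choice arises.

Key step: step 4

Assumption: 1,2,3,4-tetramethoxybenzene, isovanillin and dimethyl (1-diazo-2-oxopropyl)phosphonate are taken as commercial; enaminone 10 is expected as an E/Z mixture whose geometry is lost on ring closure, so its SMILES leaves the double bond open.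

Step 1
Reactants: 1 1,2,3,4-tetramethoxybenzene
Product: 4 2,3,4,5-tetramethoxyphenol, via 2,3,4,5-tetramethoxyphenyllithium 2 (not isolated), via dimethyl arylboronate 3 (not isolated)
Conditions: n-BuLi (1.2 equiv), TMEDA (1.2 equiv), THF, 0 °C → rt, 2 h; B(OMe)3 (2 equiv), −78 °C → rt; AcOH, 30% H2O2, 0 °C → rt
Reagents that add atoms: hydrogen peroxide OO (the phenol oxygen of 4); n-butyllithium [Li]CCCC (Li of 2 only); trimethyl borate COB(OC)OC (the B(OMe)2 group of 3 only)
Why: Directed ortho-metalation (the two free positions of 1 are equivalent and each lies ortho to OMe), borylation and oxidative ipso-hydroxylation of the arylboronate should give the phenol.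

Step 2
Reactants: 4 2,3,4,5-tetramethoxyphenol
Product: 5 2-iodo-3,4,5,6-tetramethoxyphenol
Conditions: NIS (1.05 equiv), MeCN, −20 °C → 0 °C, dark
Reagents that add atoms: N-iodosuccinimide O=C1CCC(=O)N1I
Why: Electrophilic aromatic iodination; the ring has one free carbon, ortho to OH and para to an OMe, so only one monoiodide can form, and the mild iodine source at low temperature should limit oxidation of the phenol.

Step 3
Reactants: 6 isovanillin (3-hydroxy-4-methoxybenzaldehyde)
Product: 8 5-ethynyl-2-methoxyphenol, via diazoalkene 7 (not isolated)
Conditions: dimethyl (1-diazo-2-oxopropyl)phosphonate (1.3 equiv), K2CO3 (3 equiv), MeOH, 0 °C → rt, 16 h; aq NH4Cl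
Reagents that add atoms: dimethyl (1-diazo-2-oxopropyl)phosphonate COP(=O)(OC)C(=[N+]=[N-])C(C)=O (the terminal alkyne carbon of 8; the diazo carbon and N2 of 7)
Why: Seyferth–Gilbert homologation in its Ohira–Bestmann form: methanolysis frees the diazomethylphosphonate anion, olefination of the aldehyde gives diazoalkene 7, and loss of N2 with a 1,2-hydride shift gives the alkyne, the phenoxide being meta to the aldehyde and so not deactivating it by conjugation.

Step 4
Reactants: 5 2-iodo-3,4,5,6-tetramethoxyphenol; 8 5-ethynyl-2-methoxyphenol (1.3 equiv)
Product: 11 3'-demethylnobiletin, via o-hydroxyaryl ynone 9 (not isolated), via diethylamino enone 10 (not isolated)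
Conditions: PdCl2(dppf) (5 mol %), CO (20 bar), Et2NH (0.2 M), 120 °C, 8 h, autoclave
Reagents that add atoms: carbon monoxide [C-]#[O+] (C4 and its oxygen); diethylamine CCNCC (the amino group of 10 only)
Why: Carbonylative Sonogashira coupling with in situ annulation, the known three-component flavone synthesis from an o-iodophenol, CO and a terminal alkyne: zerovalent palladium, formed in the flask from the divalent precatalyst PdCl2(dppf), inserts into the C–I bond of 5, CO insertion gives the aroylpalladium species, and amine-assisted alkynyl transfer from 8 with reductive elimination gives ynone 9, which creates C4a–C4 and C4–C3. Et2NH then adds to the ynone to give the β-amino enone 10, the ortho phenol oxygen attacks its β-carbon, and loss of Et2NH closes ring C at O1–C2 as a six-membered ring (6-endo addition–elimination) that is aromatic on formation. No stereocentre is formed. The step needs CO insertion to precede alkyne transfer, since the direct coupling product would close to a 2-arylbenzofuran; 20 bar of CO and the electron-rich arylpalladium species flanked by OH and OMe, which should insert CO readily, are meant to secure this. It needs six- over five-membered closure (flavone, not aurone), which the enaminone path secures because only the β-carbon of 10 is electrophilic. It also needs the aroylpalladium species to acylate the alkyne carbon and not the free 3'-OH of 8; this reaction type runs in neat secondary amine without amide formation taking over, and the B-ring phenol is a weaker nucleophile than that amine, so it should be tolerated.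

## Compound list
1 | 1,2,3,4-tetramethoxybenzene | COc1ccc(OC)c(OC)c1OC | starting material
2 | 2,3,4,5-tetramethoxyphenyllithium (not isolated) | [Li]c1cc(OC)c(OC)c(OC)c1OC | intermediate
3 | dimethyl (2,3,4,5-tetramethoxyphenyl)boronate (not isolated) | COB(OC)c1cc(OC)c(OC)c(OC)c1OC | intermediate
4 | 2,3,4,5-tetramethoxyphenol | Oc1cc(OC)c(OC)c(OC)c1OC | intermediate
5 | 2-iodo-3,4,5,6-tetramethoxyphenol | Oc1c(I)c(OC)c(OC)c(OC)c1OC | intermediate
6 | isovanillin, 3-hydroxy-4-methoxybenzaldehyde | O=Cc1ccc(OC)c(O)c1 | starting material
7 | 5-(2-diazoethenyl)-2-methoxyphenol (not isolated) | COc1ccc(C=C=[N+]=[N-])cc1O | intermediate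
8 | 5-ethynyl-2-methoxyphenol | C#Cc1ccc(OC)c(O)c1 | intermediate
9 | 1-(2-hydroxy-3,4,5,6-tetramethoxyphenyl)-3-(3-hydroxy-4-methoxyphenyl)prop-2-yn-1-one (not isolated) | COc1ccc(C#CC(=O)c2c(O)c(OC)c(OC)c(OC)c2OC)cc1O | intermediate
10 | 3-(diethylamino)-1-(2-hydroxy-3,4,5,6-tetramethoxyphenyl)-3-(3-hydroxy-4-methoxyphenyl)prop-2-en-1-one (not isolated, E/Z mixture) | CCN(CC)C(=CC(=O)c1c(O)c(OC)c(OC)c(OC)c1OC)c1ccc(OC)c(O)c1 | intermediate
11 | 3'-demethylnobiletin, 2-(3-hydroxy-4-methoxyphenyl)-5,6,7,8-tetramethoxy-4H-chromen-4-one | COc1ccc(-c2cc(=O)c3c(OC)c(OC)c(OC)c(OC)c3o2)cc1O | target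

**Step count and risks**
Total steps: 4. Longest linear sequence: 3 (steps 1, 2 and 4); step 3 is a one-step side branch.

Steps most likely to fail:

1. Step 4 (key step). The aroylpalladium intermediate may be captured by the free B-ring phenol or by the amine in place of the alkyne. The coupling may also run without CO and close to a benzofuran, or oxidative addition at the electron-rich, doubly ortho-substituted C–I bond may be slow, with loss of iodine by reduction. The fallback builds ring C stepwise by the classical chalcone approach, setting out from 4 and 6 and coming back at 11. Phenol 4 would be acetylated with Ac2O and BF3·OEt2 at 80 °C, with Fries migration of the acetyl group into the only free ring position, to give 1-(2-hydroxy-3,4,5,6-tetramethoxyphenyl)ethan-1-one F1. Claisen–Schmidt condensation of F1 with isovanillin 6 (excess KOH, EtOH, rt) should give (E)-1-(2-hydroxy-3,4,5,6-tetramethoxyphenyl)-3-(3-hydroxy-4-methoxyphenyl)prop-2-en-1-one F2. Oxidative cyclisation of F2 with catalytic I2 in DMSO at 120 °C should give 11.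

2. Step 2. The electrophilic iodine source may oxidise the very electron-rich p-methoxyphenol towards a quinone in place of iodinating the ring. The fallback replaces electrophilic substitution by directed metalation, setting out from 4 and coming back at 5. Phenol 4 would be protected with MOMCl and i-Pr2NEt in CH2Cl2 to give 1,2,3,4-tetramethoxy-5-(methoxymethoxy)benzene F3. Lithiation of F3 at its only free C–H (n-BuLi, THF, 0 °C), which lies between the OMOM and an OMe group, and quenching with I2 should give 1-iodo-3,4,5,6-tetramethoxy-2-(methoxymethoxy)benzene F4. Cleavage of the acetal with HCl in MeOH at rt should give 5.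

3. Step 1. Lithiation may stay incomplete, or the electron-rich phenol may be over-oxidised during the peroxide treatment. The fallback brings the oxygen in by formylation and oxygen insertion, setting out from 1 and coming back at 4. Rieche formylation of 1 (Cl2CHOMe, TiCl4, CH2Cl2, 0 °C) should give 2,3,4,5-tetramethoxybenzaldehyde F5. Baeyer–Villiger oxidation of F5 with mCPBA in CH2Cl2 should give 2,3,4,5-tetramethoxyphenyl formate F6, and methanolysis of F6 (K2CO3, MeOH, rt) should give 4.

## Further compounds
F1 | step 4 | 1-(2-hydroxy-3,4,5,6-tetramethoxyphenyl)ethan-1-one | CC(=O)c1c(O)c(OC)c(OC)c(OC)c1OC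
F2 | step 4 | (E)-1-(2-hydroxy-3,4,5,6-tetramethoxyphenyl)-3-(3-hydroxy-4-methoxyphenyl)prop-2-en-1-one | COc1ccc(/C=C/C(=O)c2c(O)c(OC)c(OC)c(OC)c2OC)cc1O
F3 | step 2 | 1,2,3,4-tetramethoxy-5-(methoxymethoxy)benzene | COCOc1cc(OC)c(OC)c(OC)c1OC
F4 | step 2 | 1-iodo-3,4,5,6-tetramethoxy-2-(methoxymethoxy)benzene | COCOc1c(I)c(OC)c(OC)c(OC)c1OC
F5 | step 1 | 2,3,4,5-tetramethoxybenzaldehyde | O=Cc1cc(OC)c(OC)c(OC)c1OC
F6 | step 1 | 2,3,4,5-tetramethoxyphenyl formate | O=COc1cc(OC)c(OC)c(OC)c1OC
A1 | direct plan | 1,2,3,4-tetramethoxybenzene | COc1ccc(OC)c(OC)c1OC
A2 | direct plan | 1-(2,3,4,5-tetramethoxyphenyl)ethan-1-one | CC(=O)c1cc(OC)c(OC)c(OC)c1OC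
A3 | direct plan | methyl 3-hydroxy-4-methoxybenzoate (methyl isovanillate) | COC(=O)c1ccc(OC)c(O)c1
A4 | direct plan | 1-(3-hydroxy-4-methoxyphenyl)-3-(2,3,4,5-tetramethoxyphenyl)propane-1,3-dione | COc1ccc(C(=O)CC(=O)c2cc(OC)c(OC)c(OC)c2OC)cc1O
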